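The earlier runs and the new flask are calculated for an exercise; noise was put on by code.

The slowness of these flasks shows in the early readings: theta already holds 10.6 % of target against 0.3 % of side product at 3.00 min, and side product then creeps up, as the candidate step of starting material with target would have it.

| setting | theta | gamma | south-west | south | east |
|---|---|---|---|---|---|
| starting material | 0.020 M | 0.020 M | 0.020 M | 0.020 M | 0.020 M |
| partner | 0.012 M | 0.018 M | 0.0240 M | 0.0240 M | 0.0240 M |
| second substrate | 4 mM | 4 mM | 4.00 mM | 4.00 mM | 4.00 mM |
| temperature | 30 °C | 52 °C | 20 °C | 40 °C | 60 °C |
| remark | run made earlier | run made earlier |  |  |  |
| time |  |  | 30 min | 30 min | 30 min |

- theta (time / min: side product / %, target / %, starting material / %): 3.00: 0.3, 10.6, 88.4; 8.00: 8.0, 9.5, 83.5; 15.0: 15.3, 10.4, 78.0; 25.0: 21.6, 8.1, 72.6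
- gamma (time / min: side product / %, target / %, starting material / %): 0.667: 1.3, 3.5, 93.6; 1.33: 2.7, 4.2, 91.8; 3.00: 8.8, 4.9, 89.2; 8.00: 12.5, 6.0, 81.5

(readings scatter by 1 percentage point)

* which of these there is most of at the end, counted by the starting material in it, south-west (side product / target / starting material)
* which of these there is most of at the end, counted by the starting material in it, south (side product / target / starting material)
* which of these there is most of at the end, counted by the starting material in it, east (side product / target / starting material)
* final amount of the leader among these, as a percentage of the starting material charged, in south-west
* final amount of the leader among these, as a percentage of the starting material charged, in south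
* final amount of the leader among these, as a percentage of the starting material charged, in east

- percent here means starting material units held: one side product counts as two
- candidate steps: starting material + partner <-> target; second substrate + partner <-> second product; 2 second substrate -> self-condensation product; starting material + target -> side product

If target stays near its balance with starting material and partner, its level follows their product, so the pace of side product follows the square of the starting material left and the first power of the partner. Such a pace has a simple consequence: call N the pace at full charge times the time, and the share of starting material left is the reciprocal of one plus N, with target not counted, so starting material and side product stand level where N equals one. We take the pace in theta between its first and last readings, divide by the square of the mean starting material, scale by the ratio of partner charged in the new flasks to that in theta and multiply by the asked time, which gives, as an estimate at theta's temperature that carries the scatter of the readings, N = 0.896; this overtaking number, the asked time over the second-order half-life of starting material, says which of starting material and side product leads.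

Was one number enough? Gamma, at 52 °C, holds less target at 3.00 min than theta at 3.00 min despite more partner, yet its side product climbs faster than theta's, and the same reckoning on gamma's readings gives N = 0.797, so both values lie below one. We assume that N carries across the remaining gaps in temperature, theta's value to south-west and south and gamma's to east, so we expect starting material to lead in each of the three flasks, with 52.7 % in south-west and south and 55.6 % in east, target not counted.

The forecast names starting material, side product and side product as leaders, at 46 %, 47 % and 50 %, and says of south “Partner released later tips it to side product”.

Starting material leads at 49.4 % in south-west, 53.0 % in south and 56.9 % in east.

    starting material + partner ⇌ target (K = 29.0 L mol⁻¹, k = 3.30 L mol⁻¹ min⁻¹, Ea = 65.0 kJ mol⁻¹, ΔH = −54.0 kJ mol⁻¹)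
    second substrate + partner ⇌ second product (K = 110 L mol⁻¹, k = 0.610 L mol⁻¹ min⁻¹, Ea = 64.0 kJ mol⁻¹, ΔH = −51.0 kJ mol⁻¹)
    2 second substrate → self-condensation product (k = 57.0 L mol⁻¹ min⁻¹, Ea = 38.0 kJ mol⁻¹)
    starting material + target → side product (k = 1.70 L mol⁻¹ min⁻¹, Ea = 44.0 kJ mol⁻¹)
    (constants at 20 °C)

Target stands at 22.4 % in south-west and 2.24 % in east, the share N leaves aside. Reading south at 2.0 h instead multiplies the time, so N grows to 3.59, above one, and starting material should be down to 21.8 % with side product ahead; south then holds 71.6 % of side product against 25.5 % of starting material.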